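**Assumption:** the target is taken as the enol tautomer drawn in the SMILES (the β-triketone tautomers interconvert). Bicyclic intermediates use indane numbering (C1 and C4 = the two carbinol carbons, C3a/C7a = ring fusion, C6 = future spiro carbon); β = face of 7a-H, α = face of 3a-H.

## Retrosynthetic overview

1. Acetyl group: last-step C-acylation of spiro-trione 30. Ring A is closed by Dieckmann condensation of diketo ester 29 (methyl ketone enolate onto the axial C6 ester).
2. Key disconnection: the C6–C(carbinol) bond, made by an intermolecular aldol between the lithium enolate of hydrindane ester 20 and gem-diprenyl aldehyde 25 (from methyl acetoacetate). Equatorial attack fixes the spiro centre.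
3. Ring B: intramolecular ester-enolate alkylation by an allylic chloride (11 → 14). The C4 carbinol comes from ozonolysis, axial Corey–Chaykovsky methylenation, thiolate opening and desulfurisation.
4. Ring C with C1/C7a/C3a: from (R)-limonene by ring contraction to cyclopentene carbaldehyde 5, epoxidation anti to the isopropenyl group, Wittig olefination and palladium/formate hydrogenolysis with inversion.
5. Ring order: C (cyclopentane) → B (cyclohexane, trans-hydrindane) → A (spiro trione).

## Route

**Step 1**
Reactants: 1 (R)-(+)-limonene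
Product: 2 (4R)-limonene 1,2-oxide (cis/trans mixture at the epoxide)
Conditions: mCPBA (1.0 equiv), NaHCO3, CH2Cl2, 0 °C
Reagents that add atoms: meta-chloroperoxybenzoic acid, OOC(=O)c1cccc(Cl)c1
Why: Prilezhaev epoxidation is faster at the trisubstituted ring alkene than at the isopropenyl group, and the two epoxide centres are destroyed in step 2 so their ratio is irrelevant.

**Step 2**
Reactants: 2 (4R)-limonene 1,2-oxide
Product: 4 (3R)-6-oxo-3-(prop-1-en-2-yl)heptanal, via limonene glycol 3 (not isolated)
Conditions: H5IO6 (1.2 equiv), THF/H2O, 0 → 25 °C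
Reagents that add atoms: water, O
Why: Acid-promoted epoxide hydrolysis followed by Malaprade glycol cleavage opens the ring without touching the stereocentre (future C3a) or the isopropenyl group.

**Step 3**
Reactants: 4 (3R)-6-oxo-3-(prop-1-en-2-yl)heptanal
Product: 5 (5S)-2-methyl-5-(prop-1-en-2-yl)cyclopent-1-ene-1-carbaldehyde
Conditions: piperidine (0.1 equiv), AcOH (0.1 equiv), toluene, 80 °C
Reagents that add atoms: none
Why: Enamine-mediated intramolecular aldol condensation (aldehyde α-carbon onto the methyl ketone, five-membered ring, then dehydration) gives the conjugated enal with the limonene stereocentre intact.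

**Step 4**
Reactants: 5 (5S)-2-methyl-5-(prop-1-en-2-yl)cyclopent-1-ene-1-carbaldehyde
Product: 6 5-methyl-2-(prop-1-en-2-yl)-6-oxabicyclo[3.1.0]hexane-1-carbaldehyde (epoxide oxygen trans to isopropenyl)
Conditions: 30% H2O2, NaOH (0.2 equiv), MeOH, 0 °C
Reagents that add atoms: hydrogen peroxide, OO
Why: Weitz–Scheffer nucleophilic epoxidation attacks only the electron-poor alkene, and ring closure occurs on the face opposite the adjacent isopropenyl group, which sets the future C1 oxygen α.

**Step 5**
Reactants: 6 epoxy aldehyde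
Product: 7 methyl (E)-3-[5-methyl-2-(prop-1-en-2-yl)-6-oxabicyclo[3.1.0]hexan-1-yl]prop-2-enoate
Conditions: Ph3P=CHCO2Me (1.3 equiv), toluene, 60 °C
Reagents that add atoms: methyl (triphenylphosphoranylidene)acetate, COC(=O)C=P(c1ccccc1)(c1ccccc1)c1ccccc1
Why: Wittig olefination with a stabilised ylide is E-selective, tolerates the epoxide, and installs the future C6 and its ester carbon.

**Step 6**
Reactants: 7 vinyl epoxide
Product: 8 methyl (2E)-3-[(1S,2R,5R)-2-hydroxy-2-methyl-5-(prop-1-en-2-yl)cyclopentyl]prop-2-enoate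
Conditions: Pd2(dba)3·CHCl3 (2.5 mol %), n-Bu3P (10 mol %), HCO2H (5 equiv), Et3N (2 equiv), 1,4-dioxane, 25 °C
Reagents that add atoms: none
Why: In this Tsuji–Trost-type hydrogenolysis zerovalent palladium ionises the allylic C–O bond anti and formate-derived hydride is delivered from the metal face to the same carbon, so H replaces O with inversion (7a-H β, side chain trans to isopropenyl, tertiary OH α retained).

**Step 7**
Reactants: 8 hydroxy enoate
Product: 9 methyl (2E)-3-[(1S,2R,5R)-2-methyl-5-(prop-1-en-2-yl)-2-(triethylsilyloxy)cyclopentyl]prop-2-enoate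
Conditions: TESOTf, 2,6-lutidine, CH2Cl2, −78 → 0 °C
Reagents that add atoms: triethylsilyl trifluoromethanesulfonate, CC[Si](CC)(CC)OS(=O)(=O)C(F)(F)F
Why: Silyl triflate silylation masks the tertiary alcohol so that it cannot lactonise or consume base in the enolate steps.

**Step 8**
Reactants: 9 silyl ether enoate
Product: 10 methyl 3-[(1S,2R,5R)-2-methyl-5-(prop-1-en-2-yl)-2-(triethylsilyloxy)cyclopentyl]propanoate
Conditions: Mg turnings (10 equiv), MeOH, 0 → 25 °C
Reagents that add atoms: none
Why: Dissolving-metal conjugate reduction with Mg in MeOH saturates only the conjugated enoate and leaves the isolated isopropenyl alkene untouched.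

**Step 9**
Reactants: 10 saturated ester
Product: 11 methyl 3-[(1S,2R,5R)-5-(3-chloroprop-1-en-2-yl)-2-methyl-2-(triethylsilyloxy)cyclopentyl]propanoate
Conditions: Ca(OCl)2, solid CO2, CH2Cl2/H2O, 0 °C
Reagents that add atoms: calcium hypochlorite, [Ca+2].[O-]Cl.[O-]Cl
Why: Ene-type allylic chlorination by HOCl converts the isopropenyl group into a 2-(chloromethyl)allyl unit with the double bond shifted to the former methyl, without affecting the ester or silyl ether.

**Step 10**
Reactants: 11 allylic chloride
Product: 14 methyl 1β-methyl-4-methylidene-1α-(triethylsilyloxy)-trans-octahydro-1H-indene-6α-carboxylate, via potassium ester enolate 12 (not isolated), via cyclised ester epimer mixture 13 (not isolated)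
Conditions: KN(SiMe3)2 (1.1 equiv), THF (0.01 M), −78 → 0 °C; then MeOH, NaOMe (0.3 equiv), 25 °C
Reagents that add atoms: none
Why: Intramolecular 6-exo-tet ester-enolate alkylation (SN2 and SN2' give the same product) closes ring B trans-fused because the two arms are trans on the cyclopentane, and methoxide equilibration puts the C6 ester equatorial (about 9:1; minor epimer recycled).

**Step 11**
Reactants: 14 methylidene hydrindane ester
Product: 16 methyl 1β-methyl-4-oxo-1α-(triethylsilyloxy)-trans-octahydro-1H-indene-6α-carboxylate, via spiro ozonide 15 (not isolated)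
Conditions: O3, CH2Cl2, −78 °C; then Me2S, −78 → 25 °C
Reagents that add atoms: ozone, [O-][O+]=O
Why: Ozonolysis with reductive work-up cleaves the only alkene to the C4 ketone under neutral conditions that do not epimerise C3a.

**Step 12**
Reactants: 16 keto ester
Product: 17 methyl 1β-methyl-1α-(triethylsilyloxy)-trans-octahydrospiro[indene-4,2'-oxirane]-6α-carboxylate (oxirane CH2 β/axial; oxygen α/equatorial)
Conditions: Me3S+ I−, n-BuLi, THF, −10 °C; then 16, −10 → 0 °C
Reagents that add atoms: trimethylsulfonium iodide, C[S+](C)C.[I-]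
Why: In the Corey–Chaykovsky reaction dimethylsulfonium methylide adds irreversibly along the axial (β) trajectory of the chair ketone, whose syn-axial positions carry only hydrogens, so the new carbon is axial and the oxygen equatorial as the target requires at C4.

**Step 13**
Reactants: 17 spiro-epoxide
Product: 18 methyl 4α-hydroxy-1β-methyl-4β-[(phenylsulfanyl)methyl]-1α-(triethylsilyloxy)-trans-octahydro-1H-indene-6α-carboxylate
Conditions: PhSH (2 equiv), K2CO3 (0.3 equiv), MeOH, 50 °C
Reagents that add atoms: thiophenol, Sc1ccccc1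
Why: SN2 epoxide opening by thiolate occurs only at the primary carbon, so the C4 configuration is untouched and the ester survives (unlike a hydride opening).

**Step 14**
Reactants: 18 β-hydroxy sulfide
Product: 19 methyl 4α-hydroxy-1β,4β-dimethyl-1α-(triethylsilyloxy)-trans-octahydro-1H-indene-6α-carboxylate
Conditions: Raney Ni (W-2), MeOH, 50 °C
Reagents that add atoms: none
Why: Raney nickel desulfurisation converts CH2SPh into the axial methyl group without affecting the ester, silyl ether or tertiary alcohol.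

**Step 15**
Reactants: 19 hydroxy ester
Product: 20 methyl (1R,3aR,4R,6R,7aS)-1,4-dimethyl-1,4-bis(triethylsilyloxy)octahydro-1H-indene-6-carboxylate
Conditions: TESOTf, 2,6-lutidine, CH2Cl2, 0 → 25 °C
Reagents that add atoms: triethylsilyl trifluoromethanesulfonate, CC[Si](CC)(CC)OS(=O)(=O)C(F)(F)F
Why: Silyl triflate silylation protects the second tertiary alcohol so that a clean mono-enolate can be formed in step 20.

**Step 16**
Reactants: 21 methyl acetoacetate
Product: 22 methyl 2-acetyl-5-methyl-2-(3-methylbut-2-en-1-yl)hex-4-enoate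
Conditions: prenyl bromide (2.5 equiv), K2CO3 (3 equiv), n-Bu4NI (cat.), DMF, 50 °C
Reagents that add atoms: prenyl bromide (1-bromo-3-methylbut-2-ene), CC(C)=CCBr
Why: Double C-alkylation of the β-keto ester with a reactive allylic bromide builds the gem-diprenyl quaternary carbon of ring A.

**Step 17**
Reactants: 22 diprenyl keto ester
Product: 23 2,2-bis(3-methylbut-2-en-1-yl)butane-1,3-diol (racemic)
Conditions: LiAlH4, THF, 0 → 25 °C
Reagents that add atoms: none
Why: Hydride reduction of both ester and ketone gives the 1,3-diol, whose new carbinol centre is later oxidised away so its configuration is irrelevant.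

**Step 18**
Reactants: 23 diol
Product: 24 3-hydroxy-2,2-bis(3-methylbut-2-en-1-yl)butanal (racemic)
Conditions: TEMPO (0.1 equiv), PhI(OAc)2 (1.1 equiv), CH2Cl2, 25 °C
Reagents that add atoms: none
Why: Oxoammonium (TEMPO) oxidation is selective for the primary alcohol over the hindered secondary one, and the aldehyde has no α-hydrogen so it cannot eliminate or epimerise.

**Step 19**
Reactants: 24 hydroxy aldehyde
Product: 25 2,2-bis(3-methylbut-2-en-1-yl)-3-(triethylsilyloxy)butanal (racemic)
Conditions: TESOTf, 2,6-lutidine, CH2Cl2, −78 °C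
Reagents that add atoms: triethylsilyl trifluoromethanesulfonate, CC[Si](CC)(CC)OS(=O)(=O)C(F)(F)F
Why: Silylation masks the future C3 ketone of ring A as a protected carbinol so that the aldehyde is the only electrophile offered to the enolate.

**Step 20 (key fragment union)**
Reactants: 20 hydrindane ester; 25 diprenyl aldehyde
Product: 27 methyl 6α-[1-hydroxy-2,2-bis(3-methylbut-2-en-1-yl)-3-(triethylsilyloxy)butyl]-1β,4β-dimethyl-1α,4α-bis(triethylsilyloxy)-trans-octahydro-1H-indene-6β-carboxylate (mixture at the two side-chain carbinols), via lithium enolate 26 (not isolated)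
Conditions: LiN(iPr)2 (1.1 equiv), THF, −78 °C; then 25 (2 equiv), −78 °C; AcOH quench at −78 °C
Reagents that add atoms: none
Why: In this intermolecular aldol addition the aldehyde (no α-hydrogen, so no proton transfer) approaches the exocyclic ester enolate from the equatorial α face, anti to the syn-axial 4β-methyl, so the ester becomes axial (β) and the new C–C bond equatorial, which is the spiro configuration of the target.

**Step 21**
Reactants: 27 aldol adduct
Product: 28 methyl 6α-[1,3-dihydroxy-2,2-bis(3-methylbut-2-en-1-yl)butyl]-1α,4α-dihydroxy-1β,4β-dimethyl-trans-octahydro-1H-indene-6β-carboxylate (mixture at the two side-chain carbinols)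
Conditions: HF·pyridine, pyridine/THF, 0 → 25 °C
Reagents that add atoms: none
Why: Buffered fluoride desilylation removes all three silyl ethers under non-basic conditions, so the congested β-hydroxy ester cannot undergo retro-aldol cleavage.

**Step 22**
Reactants: 28 tetraol
Product: 29 methyl 6α-[2,2-bis(3-methylbut-2-en-1-yl)-3-oxobutanoyl]-1α,4α-dihydroxy-1β,4β-dimethyl-trans-octahydro-1H-indene-6β-carboxylate
Conditions: Dess–Martin periodinane (3 equiv), NaHCO3, CH2Cl2, 25 °C
Reagents that add atoms: none
Why: Dess–Martin oxidation converts both secondary alcohols to ketones (merging all diastereomers into one compound) while tertiary alcohols and prenyl alkenes are inert.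

**Step 23**
Reactants: 29 diketo ester
Product: 30 spiro-trione (ring A 2,2-diprenylcyclohexane-1,3,5-trione, spiro at C4 of ring A to the hydrindane; 1α,4α-dihydroxy-1β,4β-dimethyl)
Conditions: LiN(SiMe3)2 (5 equiv), THF, −78 → 25 °C; aq. HCl work-up
Reagents that add atoms: none
Why: In this Dieckmann (intramolecular Claisen) condensation the methyl ketone carries the only enolisable hydrogens and its enolate can only close a six-membered ring onto the axial ester, with deprotonation of the resulting trione driving the reaction; the spiro centre is quaternary and unaffected.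

**Step 24**
Reactants: 30 spiro-trione
Product: 32 CNP0266834.1, via enol acetate 31 (not isolated)
Conditions: AcOH (1.1 equiv), DCC (1.2 equiv), DMAP (1.2 equiv), CH2Cl2, 25 °C
Reagents that add atoms: acetic acid, CC(=O)O
Why: Steglich-type O-acylation of the cyclic 1,3-dione enol followed by DMAP-mediated 1,3 O→C acyl shift places the acetyl group on the only carbon flanked by two carbonyls, and the tertiary alcohols are not acylated under these conditions.

## Compound list

1 | (R)-(+)-limonene, (4R)-1-methyl-4-(prop-1-en-2-yl)cyclohex-1-ene | CC1=CC[C@@H](CC1)C(C)=C | starting material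
2 | (4R)-limonene 1,2-oxide, cis/trans mixture at the epoxide carbons | CC12OC1C[C@@H](CC2)C(C)=C | intermediate
3 | (4R)-p-menth-8-ene-1,2-diol (limonene glycol), diastereomer mixture, not isolated | CC1(O)C(O)C[C@@H](CC1)C(C)=C | intermediate
4 | (3R)-6-oxo-3-(prop-1-en-2-yl)heptanal | O=CC[C@@H](CCC(C)=O)C(C)=C | intermediate
5 | (5S)-2-methyl-5-(prop-1-en-2-yl)cyclopent-1-ene-1-carbaldehyde | CC1=C(C=O)[C@@H](CC1)C(C)=C | intermediate
6 | 5-methyl-2-(prop-1-en-2-yl)-6-oxabicyclo[3.1.0]hexane-1-carbaldehyde, epoxide oxygen trans to the isopropenyl group | C[C@]12O[C@@]1(C=O)[C@@H](CC2)C(C)=C | intermediate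
7 | methyl (E)-3-[5-methyl-2-(prop-1-en-2-yl)-6-oxabicyclo[3.1.0]hexan-1-yl]prop-2-enoate, epoxide trans to isopropenyl | C[C@]12O[C@@]1(/C=C/C(=O)OC)[C@@H](CC2)C(C)=C | intermediate
8 | methyl (2E)-3-[(1S,2R,5R)-2-hydroxy-2-methyl-5-(prop-1-en-2-yl)cyclopentyl]prop-2-enoate (side chain trans to isopropenyl, cis to OH) | COC(=O)/C=C/[C@H]1[C@@H](CC[C@@]1(C)O)C(C)=C | intermediate
9 | triethylsilyl ether of 8 | COC(=O)/C=C/[C@H]1[C@@H](CC[C@@]1(C)O[Si](CC)(CC)CC)C(C)=C | intermediate
10 | methyl 3-[(1S,2R,5R)-2-methyl-5-(prop-1-en-2-yl)-2-(triethylsilyloxy)cyclopentyl]propanoate | COC(=O)CC[C@H]1[C@@H](CC[C@@]1(C)O[Si](CC)(CC)CC)C(C)=C | intermediate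
11 | methyl 3-[(1S,2R,5R)-5-(3-chloroprop-1-en-2-yl)-2-methyl-2-(triethylsilyloxy)cyclopentyl]propanoate | COC(=O)CC[C@H]1[C@@H](CC[C@@]1(C)O[Si](CC)(CC)CC)C(=C)CCl | intermediate
12 | potassium ester enolate of 11, not isolated | COC(O[K])=CC[C@H]1[C@@H](CC[C@@]1(C)O[Si](CC)(CC)CC)C(=C)CCl | intermediate
13 | cyclised hydrindane ester as C6 epimer mixture, not isolated | COC(=O)C2C[C@H]3[C@@H](CC[C@@]3(C)O[Si](CC)(CC)CC)C(=C)C2 | intermediate
14 | methyl (1R,3aR,6R,7aS)-1-methyl-4-methylidene-1-(triethylsilyloxy)octahydro-1H-indene-6-carboxylate (trans-fused; 1β-Me, 1α-OTES, 6α equatorial ester) | COC(=O)[C@@H]2C[C@H]3[C@@H](CC[C@@]3(C)O[Si](CC)(CC)CC)C(=C)C2 | intermediate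
15 | spiro 1,2,4-trioxolane (secondary ozonide) at C4 of 14, not isolated | COC(=O)[C@@H]2C[C@H]3[C@@H](CC[C@@]3(C)O[Si](CC)(CC)CC)C4(OCOO4)C2 | intermediate
16 | methyl (1R,3aR,6R,7aS)-1-methyl-4-oxo-1-(triethylsilyloxy)octahydro-1H-indene-6-carboxylate | COC(=O)[C@@H]2C[C@H]3[C@@H](CC[C@@]3(C)O[Si](CC)(CC)CC)C(=O)C2 | intermediate
17 | C4 spiro-oxirane of 16, oxirane CH2 β (axial), oxygen α (equatorial) | COC(=O)[C@@H]2C[C@H]3[C@@H](CC[C@@]3(C)O[Si](CC)(CC)CC)[C@]4(OC4)C2 | intermediate
18 | methyl 4α-hydroxy-1β-methyl-4β-[(phenylsulfanyl)methyl]-1α-(triethylsilyloxy)-trans-octahydro-1H-indene-6α-carboxylate | COC(=O)[C@@H]2C[C@H]3[C@@H](CC[C@@]3(C)O[Si](CC)(CC)CC)[C@](CSc4ccccc4)(O)C2 | intermediate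
19 | methyl (1R,3aR,4R,6R,7aS)-4-hydroxy-1,4-dimethyl-1-(triethylsilyloxy)octahydro-1H-indene-6-carboxylate (4β-Me axial, 4α-OH equatorial) | COC(=O)[C@@H]2C[C@H]3[C@@H](CC[C@@]3(C)O[Si](CC)(CC)CC)[C@](C)(O)C2 | intermediate
20 | methyl (1R,3aR,4R,6R,7aS)-1,4-dimethyl-1,4-bis(triethylsilyloxy)octahydro-1H-indene-6-carboxylate | COC(=O)[C@@H]2C[C@H]3[C@@H](CC[C@@]3(C)O[Si](CC)(CC)CC)[C@](C)(O[Si](CC)(CC)CC)C2 | intermediate
21 | methyl acetoacetate | COC(=O)CC(C)=O | starting material
22 | methyl 2-acetyl-5-methyl-2-(3-methylbut-2-en-1-yl)hex-4-enoate | COC(=O)C(CC=C(C)C)(CC=C(C)C)C(C)=O | intermediate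
23 | 2,2-bis(3-methylbut-2-en-1-yl)butane-1,3-diol, racemic | OCC(CC=C(C)C)(CC=C(C)C)C(C)O | intermediate
24 | 3-hydroxy-2,2-bis(3-methylbut-2-en-1-yl)butanal, racemic | O=CC(CC=C(C)C)(CC=C(C)C)C(C)O | intermediate
25 | 2,2-bis(3-methylbut-2-en-1-yl)-3-(triethylsilyloxy)butanal, racemic | O=CC(CC=C(C)C)(CC=C(C)C)C(C)O[Si](CC)(CC)CC | intermediate
26 | lithium enolate of 20, not isolated | COC(O[Li])=C2C[C@H]3[C@@H](CC[C@@]3(C)O[Si](CC)(CC)CC)[C@](C)(O[Si](CC)(CC)CC)C2 | intermediate
27 | aldol adduct: C6 bears the ester β (axial) and the 1-hydroxy-2,2-diprenyl-3-(triethylsilyloxy)butyl chain α (equatorial); mixture at the two side-chain carbinols | CC(O[Si](CC)(CC)CC)C(CC=C(C)C)(CC=C(C)C)C(O)[C@@]2(C[C@H]3[C@@H](CC[C@@]3(C)O[Si](CC)(CC)CC)[C@](C)(O[Si](CC)(CC)CC)C2)C(=O)OC | intermediate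
28 | tetraol from 27 (all silyl groups removed); mixture at the two side-chain carbinols | CC(O)C(CC=C(C)C)(CC=C(C)C)C(O)[C@@]2(C[C@H]3[C@@H](CC[C@@]3(C)O)[C@](C)(O)C2)C(=O)OC | intermediate
29 | methyl 6α-[2,2-bis(3-methylbut-2-en-1-yl)-3-oxobutanoyl]-1α,4α-dihydroxy-1β,4β-dimethyl-trans-octahydro-1H-indene-6β-carboxylate | CC(=O)C(CC=C(C)C)(CC=C(C)C)C(=O)[C@@]2(C[C@H]3[C@@H](CC[C@@]3(C)O)[C@](C)(O)C2)C(=O)OC | intermediate
30 | spiro-trione: the target lacking the acetyl group (drawn as triketo tautomer) | C1C(=O)C(CC=C(C)C)(CC=C(C)C)C(=O)[C@@]2(C[C@H]3[C@@H](CC[C@@]3(C)O)[C@](C)(O)C2)C1=O | intermediate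
31 | enol acetate of 30 (O-acetyl at the enol oxygen next to the diprenyl carbon), not isolated | C1=C(OC(C)=O)C(CC=C(C)C)(CC=C(C)C)C(=O)[C@@]2(C[C@H]3[C@@H](CC[C@@]3(C)O)[C@](C)(O)C2)C1=O | intermediate
32 | CNP0266834.1: trans-hydrindane with 1α-OH/1β-Me and 4α-OH (equatorial)/4β-Me (axial), spiro at C6 to the 2-acetyl-4,4-diprenyl trione ring, the carbonyl next to the acetyl-bearing carbon axial (β) | CC(=O)C1=C(O)C(CC=C(C)C)(CC=C(C)C)C(=O)[C@@]2(C[C@H]3[C@@H](CC[C@@]3(C)O)[C@](C)(O)C2)C1=O | target

## Step count and risk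

Total step count: 24. Longest linear sequence: 20 steps (steps 1–15, then 20–24, from (R)-limonene). The aldehyde branch is 4 steps (16–19).

The three steps most likely to fail:

**Step 6 (palladium/formate hydrogenolysis of the tetrasubstituted vinyl epoxide).** The risk is hydride delivery to the ester terminus or diene formation instead of inversion at the ring carbon. The fallback sets out from 6 and comes back at 8. Epoxy aldehyde 6 is reduced with SmI2 (2.2 equiv, THF/MeOH, −90 °C). The ketyl cleaves the Cα–O bond and the samarium enolate is protonated to (1S,2R,5R)-2-hydroxy-2-methyl-5-(prop-1-en-2-yl)cyclopentane-1-carbaldehyde F1. Its epimerisable α-centre settles with the formyl group trans to the isopropenyl group and cis (hydrogen-bonded) to the tertiary OH. Immediate Wittig olefination with Ph3P=CHCO2Me (CH2Cl2, 25 °C) then gives 8, so compound 7 is skipped. The ring hydrogen is set by thermodynamic protonation instead of by stereospecific hydride delivery.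

**Step 20 (aldol between a fully substituted enolate and an α-quaternary aldehyde).** The risk is low conversion or retro-aldol because of congestion. The fallback sets out from 20 and comes back at 29. The same lithium enolate is C-acylated from the equatorial face with diketene, a small unhindered acyl donor (Claisen-type acylation, THF, −78 °C, 1.0 equiv base). This gives methyl 1β,4β-dimethyl-6α-(3-oxobutanoyl)-1α,4α-bis(triethylsilyloxy)-trans-octahydro-1H-indene-6β-carboxylate F2. The quaternary carbon is then built afterwards by double C-prenylation of the 1,3-diketone methylene (prenyl bromide, K2CO3, acetone, reflux), giving methyl 6α-[2,2-bis(3-methylbut-2-en-1-yl)-3-oxobutanoyl]-1β,4β-dimethyl-1α,4α-bis(triethylsilyloxy)-trans-octahydro-1H-indene-6β-carboxylate F3. HF·pyridine removes both silyl ethers to give 29. Aldehyde 25 and compounds 27 and 28 are then not needed.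

**Step 23 (Dieckmann closure onto an axial, α-quaternary methyl ester).** The risk is a sluggish attack that lets retro-Claisen cleavage of the 2,2-disubstituted 1,3-diketone compete. The fallback sets out from 28 and comes back at 30. LiAlH4 (THF, 0 → 25 °C) reduces the ester of 28 to the primary alcohol, giving 1-[1α,4α-dihydroxy-6β-(hydroxymethyl)-1β,4β-dimethyl-trans-octahydro-1H-inden-6α-yl]-2,2-bis(3-methylbut-2-en-1-yl)butane-1,3-diol F4. Dess–Martin periodinane oxidises the primary and both secondary alcohols to 6α-[2,2-bis(3-methylbut-2-en-1-yl)-3-oxobutanoyl]-1α,4α-dihydroxy-1β,4β-dimethyl-trans-octahydro-1H-indene-6β-carbaldehyde F5. LiN(SiMe3)2 (THF, −78 °C) then closes ring A by intramolecular aldol addition of the methyl ketone enolate onto the aldehyde, which is far more electrophilic than the ester. This gives the ring A β-hydroxy diketone (the 1-hydroxy-3,5-dione analogue of 30) F6. A second Dess–Martin oxidation gives 30.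

## Further compounds

F1 | step 6 | (1S,2R,5R)-2-hydroxy-2-methyl-5-(prop-1-en-2-yl)cyclopentane-1-carbaldehyde | O=C[C@H]1[C@@H](CC[C@@]1(C)O)C(C)=C
F2 | step 20 | methyl 1β,4β-dimethyl-6α-(3-oxobutanoyl)-1α,4α-bis(triethylsilyloxy)-trans-octahydro-1H-indene-6β-carboxylate | CC(=O)CC(=O)[C@@]2(C[C@H]3[C@@H](CC[C@@]3(C)O[Si](CC)(CC)CC)[C@](C)(O[Si](CC)(CC)CC)C2)C(=O)OC
F3 | step 20 | methyl 6α-[2,2-bis(3-methylbut-2-en-1-yl)-3-oxobutanoyl]-1β,4β-dimethyl-1α,4α-bis(triethylsilyloxy)-trans-octahydro-1H-indene-6β-carboxylate | CC(=O)C(CC=C(C)C)(CC=C(C)C)C(=O)[C@@]2(C[C@H]3[C@@H](CC[C@@]3(C)O[Si](CC)(CC)CC)[C@](C)(O[Si](CC)(CC)CC)C2)C(=O)OC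
F4 | step 23 | 1-[1α,4α-dihydroxy-6β-(hydroxymethyl)-1β,4β-dimethyl-trans-octahydro-1H-inden-6α-yl]-2,2-bis(3-methylbut-2-en-1-yl)butane-1,3-diol (mixture at the two side-chain carbinols) | CC(O)C(CC=C(C)C)(CC=C(C)C)C(O)[C@@]2(C[C@H]3[C@@H](CC[C@@]3(C)O)[C@](C)(O)C2)CO
F5 | step 23 | 6α-[2,2-bis(3-methylbut-2-en-1-yl)-3-oxobutanoyl]-1α,4α-dihydroxy-1β,4β-dimethyl-trans-octahydro-1H-indene-6β-carbaldehyde | CC(=O)C(CC=C(C)C)(CC=C(C)C)C(=O)[C@@]2(C[C@H]3[C@@H](CC[C@@]3(C)O)[C@](C)(O)C2)C=O
F6 | step 23 | ring A β-hydroxy diketone: 30 with the carbonyl next to the spiro carbon on the methylene side reduced to CH(OH) (carbinol epimers) | C1C(=O)C(CC=C(C)C)(CC=C(C)C)C(=O)[C@@]2(C[C@H]3[C@@H](CC[C@@]3(C)O)[C@](C)(O)C2)C1O
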